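## Retrosynthetic overview

1. Germacrane numbering is used. The ten-membered carbocycle is C1–C10, with the E-alkene at C1=C10, the oxirane on C4–C5, the aroyloxy group on C6, the isopropyl group (its CH is C11) on C7, and OH on C8.
2. Enabling feature: ring carbon C7 carries the isopropyl CH and sits between two oxygenated ring carbons, C6 and C8. Read backwards, C11 is a former ring member, a CMe2 unit between C7 and a C8 ketone in an eleven-membered ring.
3. Disconnections:
   - The C6 ester and C8–OH come from an Evans–Tishchenko reaction of the C6-hydroxy C8-ketone.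
   - The C7–C8 bond and the isopropyl group come from a radical 1,2-acyl shift (eleven- to ten-membered ring).
   - C1–C2 comes from a B-alkyl Suzuki macrocyclisation.
   - C5–C6 comes from a dienyl Grignard reagent and an α-chloro aldehyde.
4. Order of ring formation: oxirane (step 10), eleven-membered carbocycle (step 12), ten-membered carbocycle (step 13). The arene is bought.
5. Stereochemical relay: the organocatalytic C7–Cl sets C6. C6 sets C4/C5 and, after the old C7 centre is erased, the new C7. The C6 hydroxyl then sets C8.

Key step: step 13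

Assumption: the (5S)-imidazolidinone catalyst of step 5 is taken to give the (S)-α-chloro aldehyde, as with simple alkanals. If the sense is opposite, its enantiomer is used.

## Route

Step 1
Reactants: 1 2,2-dimethylpent-4-enal; 2 propargyl bromide
Product: 4 (±)-5,5-dimethyloct-7-en-1-yn-4-ol, via allenylzinc bromide 3 (not isolated)
Conditions: Zn dust, THF/sat. aq NH4Cl, 0 °C to rt
Reagents that add atoms: none
Why: In this zinc Barbier propargylation the allenylzinc species adds through its γ-carbon (SE2') to the non-enolisable aldehyde to give the homopropargylic alcohol, and the racemic carbinol centre is erased in step 3.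

Step 2
Reactants: 4 (±)-5,5-dimethyloct-7-en-1-yn-4-ol
Product: 6 (±)-(1E)-1-iodo-2,5,5-trimethylocta-1,7-dien-4-ol, via alkenylalane 5 (not isolated)
Conditions: Me3Al (3 equiv), Cp2ZrCl2 (0.25 equiv), CH2Cl2, 0 °C to rt; then I2, THF, −30 °C; aq K2CO3
Reagents that add atoms: trimethylaluminium C[Al](C)C; iodine II
Why: In this Negishi Zr-catalysed carboalumination, syn Me–Al addition to the terminal alkyne (much faster than to the monosubstituted alkene) followed by iodinolysis with retention fixes the E-trisubstituted alkene that becomes C1=C10.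

Step 3
Reactants: 6 (±)-(1E)-1-iodo-2,5,5-trimethylocta-1,7-dien-4-ol
Product: 7 (1E)-1-iodo-2,5,5-trimethylocta-1,7-dien-4-one
Conditions: Dess–Martin periodinane, NaHCO3, CH2Cl2, 0 °C
Reagents that add atoms: none
Why: Dess–Martin oxidation under buffered neutral conditions should give the β,γ-unsaturated, α'-quaternary ketone (the future C8 acyl group) without conjugation of the alkene.

Step 4
Reactants: 7 (1E)-1-iodo-2,5,5-trimethylocta-1,7-dien-4-one
Product: 9 (6E)-7-iodo-3,3,6-trimethyl-4-oxohept-6-enal, via vicinal diol 8 (not isolated)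
Conditions: OsO4 (2 mol %), NaIO4, 2,6-lutidine, dioxane/H2O, rt
Reagents that add atoms: osmium tetroxide O=[Os](=O)(=O)=O; sodium periodate [Na+].[O-]I(=O)(=O)=O
Why: In this Lemieux–Johnson cleavage the unhindered monosubstituted alkene is dihydroxylated in preference to the electron-poor, trisubstituted iodoalkene, and the diol is cleaved in situ.

Step 5
Reactants: 9 (6E)-7-iodo-3,3,6-trimethyl-4-oxohept-6-enal
Product: 10 (2S,6E)-2-chloro-7-iodo-3,3,6-trimethyl-4-oxohept-6-enal
Conditions: (5S)-5-benzyl-2,2,3-trimethylimidazolidin-4-one·TFA (10 mol %), 2,3,4,5,6,6-hexachlorocyclohexa-2,4-dienone, acetone, −30 °C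
Reagents that add atoms: 2,3,4,5,6,6-hexachlorocyclohexa-2,4-dien-1-one O=C1C(Cl)=C(Cl)C(Cl)=C(Cl)C1(Cl)Cl
Why: In this enamine-catalysed enantioselective α-chlorination of an aldehyde (which tolerates β-quaternary substrates) only the aldehyde forms an enamine, and the benzyl group of the catalyst shields one enamine face, which sets the (S)-chloride at C7.

Step 6
Reactants: 11 propargyl alcohol
Product: 13 (2E)-3-iodo-2-methylprop-2-en-1-ol, via alkenylalane 12 (not isolated)
Conditions: Me3Al (3 equiv), Cp2ZrCl2 (0.25 equiv), CH2Cl2, 0 °C to rt; then I2, THF, −30 °C; aq K2CO3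
Reagents that add atoms: trimethylaluminium C[Al](C)C; iodine II
Why: Negishi carboalumination and iodinolysis, a syn addition, sets the E geometry of the future C4=C5 alkene.

Step 7
Reactants: 13 (2E)-3-iodo-2-methylprop-2-en-1-ol
Product: 14 (2E)-3-iodo-2-methylprop-2-enal
Conditions: MnO2, CH2Cl2, rt
Reagents that add atoms: none
Why: MnO2 oxidises the allylic alcohol without touching the vinyl iodide or its geometry.

Step 8
Reactants: 14 (2E)-3-iodo-2-methylprop-2-enal
Product: 15 (1E)-1-iodo-2-methylbuta-1,3-diene
Conditions: Ph3PCH3Br, KOtBu, THF, 0 °C; used as a solution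
Reagents that add atoms: methyltriphenylphosphonium bromide C[P+](c1ccccc1)(c1ccccc1)c1ccccc1.[Br-]
Why: Wittig methylenation of the enal gives the iododiene, whose vinyl group later supplies C2 and C3.

Step 9
Reactants: 15 (1E)-1-iodo-2-methylbuta-1,3-diene; 10 (2S,6E)-2-chloro-7-iodo-3,3,6-trimethyl-4-oxohept-6-enal
Product: 17 (1E,6S,7R,8E)-6-chloro-7-hydroxy-1-iodo-2,5,5,9-trimethylundeca-1,8,10-trien-4-one, via dienylmagnesium chloride 16 (not isolated)
Conditions: 15, i-PrMgCl·LiCl, THF, 0 °C to rt; then 10, −78 °C; aq NH4Cl
Reagents that add atoms: none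
Why: After iodine–magnesium exchange with retention, the 1,2-addition to the α-chloro aldehyde under Cornforth–Evans control should give the anti chlorohydrin, so the C7 chloride sets the C6 carbinol, and the aldehyde reacts far faster than the neopentyl-type ketone at −78 °C.

Step 10
Reactants: 17 anti chlorohydrin dienol
Product: 18 (1E,6S,7R)-6-chloro-7-[(2R,3R)-3-ethenyl-3-methyloxiran-2-yl]-7-hydroxy-1-iodo-2,5,5-trimethylhept-1-en-4-one
Conditions: VO(acac)2 (5 mol %), t-BuOOH (decane), toluene, 0 °C
Reagents that add atoms: tert-butyl hydroperoxide CC(C)(C)OO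
Why: In this hydroxyl-directed vanadium epoxidation only the allylic C4=C5 alkene reacts, and A1,3 strain between the C6 substituents and the cis methyl on C4 fixes the reactive rotamer, which gives the threo epoxy alcohol with (4R,5R) configuration.

Step 11
Reactants: 18 epoxy alcohol
Product: 19 triethylsilyl ether of 18
Conditions: Et3SiCl, imidazole, DMAP (cat.), CH2Cl2, 0 °C to rt
Reagents that add atoms: chlorotriethylsilane CC[Si](Cl)(CC)CC
Why: Silylation blocks epoxide formation from the chlorohydrin under the basic coupling conditions and places the bulky group on O6 that steers step 13.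

Step 12
Reactants: 19 triethylsilyl ether
Product: 21 (1R,2R,3S,7E,11R)-3-chloro-4,4,7,11-tetramethyl-2-(triethylsilyloxy)-12-oxabicyclo[9.1.0]dodec-7-en-5-one (eleven-membered carbocycle; germacrane locants 4R,5R,6R,7S), via B-alkyl-9-BBN borane 20 (not isolated)
Conditions: 9-BBN, THF, 0 °C to rt; then slow addition to Pd(dppf)Cl2 (15 mol %), AsPh3, Cs2CO3, DMF/THF/H2O, 2 mM, rt to 45 °C
Reagents that add atoms: none
Why: In this B-alkyl Suzuki–Miyaura macrocyclisation, 9-BBN adds anti-Markovnikov to the only monosubstituted alkene (the hindered ketone reacts slowly), and the sp3–sp2 coupling closes C1–C2 with retention of the E-alkene.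

Step 13
Reactants: 21 eleven-membered β-chloro ketone
Product: 22 (1R,2S,3S,6E,10R)-6,10-dimethyl-3-(propan-2-yl)-2-(triethylsilyloxy)-11-oxabicyclo[8.1.0]undec-6-en-4-one (ten-membered carbocycle; germacrane locants 4R,5R,6S,7S)
Conditions: (Me3Si)3SiH (1.5 equiv), AIBN (0.2 equiv, in portions), toluene (0.01 M), 90 °C
Reagents that add atoms: none
Why: Proposed new method: the silyl radical abstracts chlorine from C7, the secondary C7 radical adds 3-exo to the C8 carbonyl, and the cyclopropyloxy radical opens by β-scission of the C8–CMe2 bond, so the acyl carbon moves from the quaternary carbon to C7, the eleven-membered ring becomes the ten-membered one, and the expelled ring atom appears as a tertiary radical that takes H from the silane and becomes the isopropyl group. The closest known reaction type is the 1,2-acyl shift of β-keto alkyl radicals (Dowd–Beckwith ring expansion, radical 1,2-carbonyl migration in α-quaternary β,γ-unsaturated carbonyl compounds), run here in the ring-contracting direction on a medium ring. The ten-membered ring closes by this 3-exo-trig/β-scission sequence, and the oxirane, which is not adjacent to either radical centre, is left intact. The new C7 centre is controlled by C6: with H6 eclipsing the CMe2 group, the acyl carbon reaches C7 anti to the bulky OSiEt3 group and gauche to C5, the only torsion the ring allows, which places the isopropyl group trans to O6, and because the radical is planar both C7 epimers of 21 converge on the same product. The shift has to outrun H transfer to the secondary radical and transannular addition to C1=C10, and this is secured by the slow H donor at low concentration, the secondary-to-tertiary radical gain, relief of the CMe2/CH(OSi) crowding, and the fact that attack on C10 would build two adjacent quaternary carbons.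

Step 14
Reactants: 22 ten-membered silyloxy ketone
Product: 23 (1R,2S,3S,6E,10R)-2-hydroxy-6,10-dimethyl-3-(propan-2-yl)-11-oxabicyclo[8.1.0]undec-6-en-4-one
Conditions: HF·pyridine, pyridine, THF, 0 °C
Reagents that add atoms: none
Why: Buffered fluoride desilylation is tolerated by trisubstituted epoxides and β-hydroxy ketones and avoids base, so no retro-aldol reaction, C7 epimerisation or alkene conjugation is expected.

Step 15
Reactants: 23 β-hydroxy ketone; 24 3,4,5-trimethoxybenzaldehyde
Product: 26 target, (1R,2S,3R,4R,6E,10R)-4-hydroxy-6,10-dimethyl-3-(propan-2-yl)-11-oxabicyclo[8.1.0]undec-6-en-2-yl 3,4,5-trimethoxybenzoate (germacrane locants 4R,5R,6S,7R,8R), via samarium-bound hemiacetal 25 (not isolated)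
Conditions: 24 (5 equiv), SmI2 (0.3 equiv), THF, −10 °C
Reagents that add atoms: none
Why: In this Evans–Tishchenko reduction the O6 hemiacetal delivers its hydride intramolecularly to the Sm-bound C8 ketone through a chair transition state, which gives the 1,3-anti alcohol (8R) and leaves the aroyl group on O6 in the same operation.

## Compound list

1 | 2,2-dimethylpent-4-enal | O=CC(C)(C)CC=C | starting material
2 | propargyl bromide | BrCC#C | starting material
3 | allenylzinc bromide | Br[Zn]C=C=C | intermediate
4 | (±)-5,5-dimethyloct-7-en-1-yn-4-ol | C#CCC(O)C(C)(C)CC=C | intermediate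
5 | alkenylalane (O-aluminated) from 4 | C[Al](C)/C=C(C)/CC(O[Al](C)C)C(C)(C)CC=C | intermediate
6 | (±)-(1E)-1-iodo-2,5,5-trimethylocta-1,7-dien-4-ol | I/C=C(C)/CC(O)C(C)(C)CC=C | intermediate
7 | (1E)-1-iodo-2,5,5-trimethylocta-1,7-dien-4-one | I/C=C(C)/CC(=O)C(C)(C)CC=C | intermediate
8 | (1E)-7,8-dihydroxy-1-iodo-2,5,5-trimethyloct-1-en-4-one | I/C=C(C)/CC(=O)C(C)(C)CC(O)CO | intermediate
9 | (6E)-7-iodo-3,3,6-trimethyl-4-oxohept-6-enal | I/C=C(C)/CC(=O)C(C)(C)CC=O | intermediate
10 | (2S,6E)-2-chloro-7-iodo-3,3,6-trimethyl-4-oxohept-6-enal | I/C=C(C)/CC(=O)C(C)(C)[C@H](Cl)C=O | intermediate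
11 | propargyl alcohol | OCC#C | starting material
12 | alkenylalane (O-aluminated) from 11 | C[Al](C)/C=C(C)/CO[Al](C)C | intermediate
13 | (2E)-3-iodo-2-methylprop-2-en-1-ol | OC/C(C)=C/I | intermediate
14 | (2E)-3-iodo-2-methylprop-2-enal | O=C/C(C)=C/I | intermediate
15 | (1E)-1-iodo-2-methylbuta-1,3-diene | C=C/C(C)=C/I | intermediate
16 | [(1E)-2-methylbuta-1,3-dienyl]magnesium chloride | C=C/C(C)=C/[Mg]Cl | intermediate
17 | anti chlorohydrin dienol (6R,7S in germacrane locants) | O[C@H](/C=C(C)/C=C)[C@@H](Cl)C(C)(C)C(=O)C/C(C)=C/I | intermediate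
18 | threo epoxy alcohol (4R,5R,6R,7S) | O[C@H]([C@H]1O[C@]1(C)C=C)[C@@H](Cl)C(C)(C)C(=O)C/C(C)=C/I | intermediate
19 | triethylsilyl ether of 18 | CC[Si](CC)(CC)O[C@H]([C@H]1O[C@]1(C)C=C)[C@@H](Cl)C(C)(C)C(=O)C/C(C)=C/I | intermediate
20 | B-alkyl-9-BBN borane from 19 | CC[Si](CC)(CC)O[C@H]([C@H]1O[C@]1(C)CCB1C2CCCC1CCC2)[C@@H](Cl)C(C)(C)C(=O)C/C(C)=C/I | intermediate
21 | eleven-membered β-chloro ketone (4R,5R,6R,7S) | CC[Si](CC)(CC)O[C@H]1[C@@H](Cl)C(C)(C)C(=O)C/C(C)=C/CC[C@@]2(C)O[C@H]12 | intermediate
22 | ten-membered silyloxy ketone (4R,5R,6S,7S) | CC[Si](CC)(CC)O[C@H]1[C@H](C(C)C)C(=O)C/C(C)=C/CC[C@@]2(C)O[C@H]12 | intermediate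
23 | ten-membered β-hydroxy ketone (4R,5R,6S,7S) | O[C@H]1[C@H](C(C)C)C(=O)C/C(C)=C/CC[C@@]2(C)O[C@H]12 | intermediate
24 | 3,4,5-trimethoxybenzaldehyde | COc1cc(C=O)cc(OC)c1OC | starting material
25 | O6 hemiacetal of 23 with 24 (shown metal-free) | COc1cc(C(O)O[C@H]2[C@H](C(C)C)C(=O)C/C(C)=C/CC[C@@]3(C)O[C@H]23)cc(OC)c1OC | intermediate
26 | CNP0279501.1 (4R,5R,6S,7R,8R) | COc1cc(C(=O)O[C@H]2[C@H](C(C)C)[C@H](O)C/C(C)=C/CC[C@@]3(C)O[C@H]23)cc(OC)c1OC | target

## Step count and risks

Total step count: 15. Longest linear sequence: 12 steps (steps 1–5 and 9–15).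

**Step 13 (riskiest).** What may go wrong:
- Hydrogen transfer to the unrearranged secondary radical.
- An unfavourable position of the acyl-shift equilibrium, caused by the extra strain of the ten-membered ring.
- Transannular radical addition to the C1=C10 alkene.
- E/Z isomerisation of that alkene induced by the silyl radical.

Fallback: the two bond changes are separated and each is made irreversible.
- Setting out from 21, the C7–C8 bond is closed reductively. The method is 1,3-reductive cyclisation of the β-halo ketone with SmI2/HMPA in THF at −78 °C, driven by formation of the Sm–O bond. This gives the bicyclo[8.1.0] cyclopropanol F1.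
- F1 is then opened by one-electron oxidation (cyclopropanol to β-keto radical chemistry) with manganese(III) tris(2-pyridinecarboxylate) and excess Bu3SnH in DMF at 0 °C.
- β-Scission of the cyclopropyloxy radical gives the tertiary radical kinetically, and this radical is capped at once. The fallback returns to the route at 22.

**Step 12.** What may go wrong:
- Slow transmetalation of a borane next to a fully substituted epoxide carbon.
- Oligomerisation.
- Base-induced conjugation of the β,γ-unsaturated ketone.
- Loss of the silyl group.

Fallback: the ring is closed before the oxirane exists, and the epoxide is then made under macrocyclic and hydroxyl control.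
- Setting out from 17, silylation gives the dienol silyl ether F2.
- Hydroboration and Suzuki macrocyclisation of F2 give the eleven-membered dienone silyl ether F3.
- HF·pyridine frees the macrocyclic allylic alcohol F4.
- VO(acac)2/t-BuOOH epoxidises the allylic C4=C5 alkene of F4 to the macrocyclic epoxy alcohol F5.
- Silylation of F5 returns to the route at 21.

**Step 15.** What may go wrong:
- Retro-aldol opening of the strained ring on the samarium alkoxide.
- Slow hemiacetal formation with the electron-rich aldehyde.
- Migration of the aroyl group from O6 to O8.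

Fallback: acylation and reduction are separated, and C8 is set by the reagent.
- Setting out from 23, 3,4,5-trimethoxybenzoyl chloride with pyridine and DMAP at 0 °C gives the keto ester F6.
- (S)-Me-CBS oxazaborolidine with catecholborane at −40 °C reduces F6, with branched C7 as the large group and C9H2 as the small group. This should give the 8R alcohol and return to the route at 26.

## Further compounds

F1 | step 13 | bicyclo[8.1.0] cyclopropanol (C7–C8–C11 three-membered ring, either carbinol epimer) | CC[Si](CC)(CC)O[C@H]1[C@@H]3C(C)(C)C3(O)C/C(C)=C/CC[C@@]2(C)O[C@H]12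
F2 | step 12 | triethylsilyl ether of 17 | CC[Si](CC)(CC)O[C@H](/C=C(C)/C=C)[C@@H](Cl)C(C)(C)C(=O)C/C(C)=C/I
F3 | step 12 | eleven-membered (E,E)-dienone silyl ether | CC[Si](CC)(CC)O[C@H]1[C@@H](Cl)C(C)(C)C(=O)C/C(C)=C/CC/C(C)=C/1
F4 | step 12 | eleven-membered allylic alcohol | O[C@H]1[C@@H](Cl)C(C)(C)C(=O)C/C(C)=C/CC/C(C)=C/1
F5 | step 12 | eleven-membered epoxy alcohol | O[C@H]1[C@@H](Cl)C(C)(C)C(=O)C/C(C)=C/CC[C@@]2(C)O[C@H]12
F6 | step 15 | C8-keto 3,4,5-trimethoxybenzoate | COc1cc(C(=O)O[C@H]2[C@H](C(C)C)C(=O)C/C(C)=C/CC[C@@]3(C)O[C@H]23)cc(OC)c1OC
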